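**Assumption:** atom locants in names are the ent‑kaurane numbers of the target (C6 = acetal carbon, C7 = lactone C=O, C15 = ketone, C17 = methyl). Silyl and stannyl groups in reagents are treated as masking groups, not skeleton atoms.

## Retrosynthetic overview

1. Ludongnin I ⇐ exo‑face hydrogenation of the 16‑methylene‑15‑ketone (sets C16) ⇐ 5‑exo vinyl‑radical closure of ring D (C13–C16).
2. Ring C ⇐ Diels–Alder of butadiene onto the 8‑formyl‑Δ8(9) spiro‑lactone; C10 controls C8 and C9.
3. Spiro‑lactone ⇐ Ti(III) radical opening of a C10 spiro‑epoxide and Giese addition to methyl acrylate (C9–C10 bond, quaternary C10) — the key step.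
4. Epoxide ⇐ cis‑fused keto‑acetal ⇐ asymmetric conjugate addition to 3‑methylcyclohexenone (C4) plus orthoformate Mukaiyama reaction (C6).
5. Ring order: A → tetrahydrofuran acetal → spiro‑lactone → C → D.

## Route

**Step 1**
Reactants: 1, 3‑methylcyclohex‑2‑en‑1‑one; 2, [(isopropoxy)dimethylsilyl]methylmagnesium chloride
Product: 3, {[(1R)‑1‑methyl‑3‑(trimethylsilyloxy)cyclohex‑2‑en‑1‑yl]methyl}(isopropoxy)dimethylsilane
Conditions: Cu(OTf)2 (3 mol %), chiral NHC·HCl (4 mol %), Et2O, −30 °C; then TMSCl, Et3N, THF, −30 °C → rt
Reagents that add atoms: 2, CC(C)O[Si](C)(C)C[Mg]Cl; chlorotrimethylsilane, C[Si](C)(C)Cl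
Why: Cu–NHC‑catalysed asymmetric conjugate addition of a Grignard reagent to a β‑substituted cyclohexenone creates quaternary C4 (R; ligand enantiomer chosen accordingly), and silylation traps the enolate regiospecifically as the C5=C10 enol ether (this masked‑hydroxymethyl Grignard is untested in the asymmetric version).

**Step 2**
Reactants: 3; 4, trimethyl orthoformate
Product: 5, (3R)‑2‑(dimethoxymethyl)‑3‑methyl‑3‑{[(isopropoxy)dimethylsilyl]methyl}cyclohexan‑1‑one (C5 epimers)
Conditions: HC(OMe)3, TMSOTf, CH2Cl2, −78 °C
Reagents that add atoms: 4, COC(OC)OC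
Why: Mukaiyama‑type addition of the silyl enol ether to the dimethoxycarbenium ion installs C6 at the acetal oxidation level only at C5; the C5 configuration is corrected in step 3.

**Step 3**
Reactants: 5
Product: 6, (1S,3aR,7aS)‑1‑methoxy‑3a‑methylhexahydro‑2‑benzofuran‑7(1H)‑one
Conditions: KF, KHCO3, 30% H2O2, THF/MeOH, rt; then Na2S2O3; CSA (cat.), MeOH, rt
Reagents that add atoms: hydrogen peroxide, OO
Why: Tamao oxidation converts C–Si to C19–OH, and acid‑catalysed transacetalisation closes the five‑membered mixed acetal while C5 (α to the ketone) and C6 equilibrate to the cis‑fused bicycle with the OMe on the convex face (trans to C10).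

**Step 4**
Reactants: 6; 7, chloroiodomethane
Product: 8, C10 spiro‑epoxide of 6 (1S,3aR,7aR; both epimers at the spiro carbon)
Conditions: ICH2Cl, n‑BuLi, THF, −78 °C → rt
Reagents that add atoms: 7, ClCI
Why: in‑situ chloromethyllithium adds to the hindered ketone without enolisation or β‑elimination of the β‑keto acetal and the chlorohydrin alkoxide closes to the epoxide (C20); the spiro configuration is irrelevant because C10 becomes a radical next.

**Step 5 (key step)**
Reactants: 8; 9, methyl acrylate
Product: 10, spiro‑δ‑lactone (4R,5R,6S,10R)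
Conditions: Cp2TiCl2 (2.5 equiv), Zn, THF, rt, 9 (5 equiv); then DBU (cat.), PhMe, 80 °C
Reagents that add atoms: 9, C=CC(=O)OC
Why: Ti(III) reductive epoxide opening (Nugent–RajanBabu) gives the tertiary C10 radical, which undergoes Giese addition to the acrylate on the face anti to C6 of the cis‑fused bicycle, forming C9–C10 and quaternary C10 (R); the Ti alkoxide/hydroxy ester then lactonises.

**Step 6**
Reactants: 10; 11, ethyl formate
Product: 12, 8‑(hydroxymethylene) spiro‑lactone (enol form of the 8‑formyl lactone)
Conditions: NaH, HCO2Et, THF, 0 °C → rt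
Reagents that add atoms: 11, CCOC=O
Why: Claisen formylation of the lactone enolate at C8 (the only enolisable position) introduces C15 as a stable hydroxymethylene group.

**Step 7**
Reactants: 12
Product: 13, 8‑formyl‑Δ8(9) spiro‑lactone (4R,5R,6S,10R)
Conditions: PhSeCl, pyridine, CH2Cl2, 0 °C; then 30% H2O2, 0 °C; used crude
Reagents that add atoms: none
Why: α‑selenenylation of the 1,3‑dicarbonyl followed by selenoxide syn‑elimination toward C9 gives the doubly activated 2‑formyl enoate dienophile.

**Step 8**
Reactants: 13; 14, buta‑1,3‑diene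
Product: 15, Diels–Alder adduct (4R,5R,6S,8S,9S,10R): ring C with a C12=C13 alkene and CHO on quaternary C8
Conditions: butadiene (excess), CH2Cl2, sealed tube, 0 °C → rt (ZnCl2 10 mol % if sluggish)
Reagents that add atoms: 14, C=CC=C
Why: Diels–Alder addition to the doubly activated alkene is suprafacial, so C7 and C10 stay cis on ring C, and the diene attacks C9 on the face anti to the bulky C5 branch of the spiro ring A, setting C8 and C9 (S,S).

**Step 9**
Reactants: 15; 16, ethynylmagnesium bromide
Product: 17, C15 propargylic alcohol (both C15 epimers)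
Conditions: HC≡CMgBr, THF, −78 → −20 °C
Reagents that add atoms: 16, C#C[Mg]Br
Why: Grignard 1,2‑addition is chemoselective for the neopentyl aldehyde over the hindered lactone; the C15 configuration is removed in step 11.

**Step 10**
Reactants: 17
Product: 18, bicyclo[3.2.1]octane allylic alcohol (4R,5R,6S,8S,9S,10R,13R) with a C16=C17 exocyclic methylene
Conditions: Bu3SnH (1.5 equiv), AIBN, PhH (0.05 M), 80 °C; then PPTS, MeOH/CH2Cl2, rt
Reagents that add atoms: none
Why: the stannyl radical adds to the terminal alkyne carbon, the C16 vinyl radical closes 5‑exo‑trig onto C13 (only the cis bridge is possible, fixing C13) and the C12 radical is reduced; mild acid then removes tin from the vinylstannane, and a relatively high Bu3SnH concentration suppresses rearrangement to the bicyclo[2.2.2] skeleton.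

**Step 11**
Reactants: 18
Product: 19, 16‑methylene‑15‑ketone
Conditions: Dess–Martin periodinane, NaHCO3, CH2Cl2, rt
Reagents that add atoms: none
Why: buffered Dess–Martin oxidation of the secondary allylic alcohol gives the α‑methylene cyclopentanone without touching the acetal or lactone.

**Step 12**
Reactants: 19
Product: 20, ludongnin I
Conditions: H2 (1 atm), 10% Pd/C, EtOAc, rt
Reagents that add atoms: none
Why: heterogeneous hydrogenation of the exocyclic enone delivers H to the exo face of the bicyclo[3.2.1]octane (anti to the C11–C12 bridge), giving the 16R methyl (syn to C12) under neutral conditions that do not epimerise C16.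

## Compound list

1 | 3‑methylcyclohex‑2‑en‑1‑one | CC1=CC(=O)CCC1 | starting material
2 | [(isopropoxy)dimethylsilyl]methylmagnesium chloride (masked HOCH2 unit) | CC(C)O[Si](C)(C)C[Mg]Cl | starting material
3 | (R)‑silyl enol ether | CC(C)O[Si](C)(C)C[C@]1(C)CCCC(O[Si](C)(C)C)=C1 | intermediate
4 | trimethyl orthoformate | COC(OC)OC | starting material
5 | (3R)‑β‑keto dimethyl acetal | CC(C)O[Si](C)(C)C[C@]1(C)CCCC(=O)C1C(OC)OC | intermediate
6 | (1S,3aR,7aS)‑keto acetal | CO[C@H]1OC[C@]2(C)CCCC(=O)[C@H]12 | intermediate
7 | chloroiodomethane | ClCI | starting material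
8 | spiro‑epoxide | CO[C@H]1OC[C@]2(C)CCCC3(CO3)[C@H]12 | intermediate
9 | methyl acrylate | C=CC(=O)OC | starting material
10 | spiro‑δ‑lactone | CO[C@H]1OC[C@]2(C)CCC[C@]3(COC(=O)CC3)[C@H]12 | intermediate
11 | ethyl formate | CCOC=O | starting material
12 | 8‑hydroxymethylene lactone | CO[C@H]1OC[C@]2(C)CCC[C@]3(COC(=O)C(=CO)C3)[C@H]12 | intermediate
13 | 8‑formyl‑Δ8(9) lactone | CO[C@H]1OC[C@]2(C)CCC[C@]3(COC(=O)C(C=O)=C3)[C@H]12 | intermediate
14 | buta‑1,3‑diene | C=CC=C | starting material
15 | Diels–Alder adduct (aldehyde) | CO[C@H]1OC[C@]2(C)CCC[C@]3(COC(=O)[C@@]4(C=O)CC=CC[C@H]43)[C@H]12 | intermediate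
16 | ethynylmagnesium bromide | C#C[Mg]Br | starting material
17 | propargylic alcohol | CO[C@H]1OC[C@]2(C)CCC[C@]3(COC(=O)[C@@]4(C(O)C#C)CC=CC[C@H]43)[C@H]12 | intermediate
18 | 16‑methylene‑15‑ol | CO[C@H]1OC[C@]2(C)CCC[C@]3(COC(=O)[C@@]45C[C@@H](CC[C@H]43)C(=C)C5O)[C@H]12 | intermediate
19 | 16‑methylene‑15‑ketone | CO[C@H]1OC[C@]2(C)CCC[C@]3(COC(=O)[C@@]45C[C@@H](CC[C@H]43)C(=C)C5=O)[C@H]12 | intermediate
20 | ludongnin I | CO[C@H]1OC[C@]2(C)CCC[C@]3(COC(=O)[C@@]45C[C@@H](CC[C@H]43)[C@@H](C)C5=O)[C@H]12 | target

## Summary

Total steps: 12. Longest linear sequence: 12 (fully linear).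

Steps most likely to fail, with fallbacks:

- **Step 5** (diastereoselectivity at C10; competing reduction or β‑hydride elimination of the hindered tertiary radical). Fallback: set C10 by polar chemistry. Homologate ketone 6 to the C10 carbaldehyde, carry out an enamine/enolate Michael addition to methyl acrylate anti to C6, then reduce with NaBH4 and lactonise.
- **Step 8** (facial selectivity at C9 and fragility of dienophile 13). Fallback: build ring C stepwise. Make the Δ8(9) lactone from 10 by selenoxide elimination, add an allyl group at C9 by conjugate addition, allylate and formylate C8, then close ring C by ring‑closing metathesis.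
- **Step 1** (enantioselectivity with the silylmethyl Grignard). Fallback: reverse the roles of nucleophile and substrate. Add methyl (AlMe3, Cu–phosphoramidite) to 3‑(silyloxymethyl)cyclohex‑2‑enone, made from cyclohexane‑1,3‑dione, to create the same C4 centre.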